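**Plan**

1. Oxolane numbering used here: O1, C2 (aryl), C3 (CH2OH), C4 (aroyl), C5. First cut: the aroyl C(=O)–aryl bond. The target is a γ-hydroxy ketone whose ketone carbon (on C4) and CH2OH carbon (on C3) are 1,4-related and cis, so both can be folded back into one cis-fused γ-lactone ring (the 3,7-dioxabicyclo[3.3.0]octan-2-one 9), which 3,4,5-trimethoxyphenyllithium opens.
2. Second cut: the C4–C5 bond (carbon alpha to the lactone carbonyl to the OCH2 carbon), made as an enol ether by O-to-C formyl transfer and then hydrogenated. Third cut: the ArCH(O)–C3 bond, made by an aldol reaction of 3,4-dimethoxybenzaldehyde with methyl 4-oxobutanoate.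
3. Forward order: aldol chain and lactone ring (step 1), oxolane ring (steps 2 and 3), saturation (step 4), aryl ketone with opening of the lactone ring (step 5).
4. Stereochemistry: (S)-proline sets the C3 centre and a provisional carbinol centre. Mitsunobu inversion turns that carbinol into the C2 configuration. Hydrogenation from the convex face sets C4 cis to C3, and the lactone ring holds C3/C4 cis until the last step.

Key step: step 5

Remark: the target is planned as the open γ-hydroxy aryl ketone; any cyclic hemiketal tautomer present in solution is the same compound in equilibrium.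

**Step 1**
Reactants: 1 3,4-dimethoxybenzaldehyde; 2 methyl 4-oxobutanoate
Product: 5 (4R)-4-[(R)-(3,4-dimethoxyphenyl)(hydroxy)methyl]oxolan-2-one, via aldol aldehyde 3 (not isolated), via diol ester 4 (not isolated)
Conditions: 2 (3 equiv), (S)-proline (30 mol%), DMF, 4 °C; then MeOH, NaBH4, −20 °C; aq. NH4Cl; PPTS (cat.), CH2Cl2, rt
Reagents that add atoms: none
Why: Proline-catalysed direct cross-aldol reaction of two aldehydes, in which the (S)-proline enamine of 2 adds to 1 through the hydrogen-bonded chair-like transition state and should give the anti aldol 3 with the (3S,4R) configuration under catalyst control; NaBH4 reduction of the formyl group and lactonisation of the new primary alcohol onto the methyl ester then trap it as 5 before the alpha centre can epimerise.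

**Step 2**
Reactants: 5 (4R)-4-[(R)-(3,4-dimethoxyphenyl)(hydroxy)methyl]oxolan-2-one
Product: 6 (S)-(3,4-dimethoxyphenyl)[(3R)-5-oxooxolan-3-yl]methyl formate
Conditions: PPh3, HCO2H, DIAD, toluene, −20 °C to rt
Reagents that add atoms: formic acid, O=CO
Why: Mitsunobu esterification, in which the alkoxyphosphonium ion of the hindered secondary benzylic alcohol is displaced by formate (small and acidic) in an SN2 step that inverts the carbinol carbon from R to S, the configuration needed at the aryl-bearing carbon of the oxolane, while the lactone and the neighbouring stereocentre are untouched.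

**Step 3**
Reactants: 6 (S)-(3,4-dimethoxyphenyl)[(3R)-5-oxooxolan-3-yl]methyl formate
Product: 8 (3aR,4S)-4-(3,4-dimethoxyphenyl)-3a,4-dihydro-1H,3H-furo[3,4-c]furan-1-one, via lactol 7 (not isolated)
Conditions: 6 added to LiN(SiMe3)2 (2.1 equiv), THF, −78 to −20 °C; AcOH; then PPTS (cat.), 4 Å MS, toluene, 70 °C
Reagents that add atoms: none
Why: Intramolecular Claisen condensation of the Baker–Venkataraman (O-to-C acyl transfer) type, in which the lithium enolate of the lactone attacks the tethered, highly electrophilic formate carbonyl in a 5-exo-trig closure that can only give the cis-fused lactol 7 and never breaks the benzylic C–O bond, so the configuration set in step 2 is kept; acid-catalysed loss of water towards the acidic alpha hydrogen then gives the conjugated enol ether 8.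

**Step 4**
Reactants: 8 (3aR,4S)-4-(3,4-dimethoxyphenyl)-3a,4-dihydro-1H,3H-furo[3,4-c]furan-1-one
Product: 9 (3aR,4S,6aR)-4-(3,4-dimethoxyphenyl)tetrahydro-1H,3H-furo[3,4-c]furan-1-one
Conditions: H2 (1 atm), 5% Rh/Al2O3, EtOAc, rt
Reagents that add atoms: none
Why: Heterogeneous catalytic hydrogenation (syn addition) of the trisubstituted enol ether, in which H2 should be delivered to the convex face of the folded bicycle (the face of the ring-fusion hydrogen) because the lactone ring blocks the other face and a trans-fused 5,5-system is strongly disfavoured both kinetically and, at this epimerisable centre, thermodynamically, which sets the carbon alpha to the carbonyl cis to its neighbour; Rh on Al2O3 is preferred to Pd/C to spare the electron-rich benzylic C–O bond.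

**Step 5**
Reactants: 9 (3aR,4S,6aR)-4-(3,4-dimethoxyphenyl)tetrahydro-1H,3H-furo[3,4-c]furan-1-one; 10 5-bromo-1,2,3-trimethoxybenzene
Product: 13 [(3R,4R,5S)-5-(3,4-dimethoxyphenyl)-4-(hydroxymethyl)oxolan-3-yl](3,4,5-trimethoxyphenyl)methanone, via aryllithium 11 (not isolated), via lithium hemiketalate 12 (not isolated)
Conditions: 10, n-BuLi (1.05 equiv), THF, −78 °C; transfer into 9, THF, −78 °C; AcOH in THF at −78 °C, then warm
Reagents that add atoms: none
Why: Aryllithium 11, made by bromine–lithium exchange, adds to the lactone carbonyl of 9 to give the lithium hemiketalate 12, which should persist at −78 °C and release the aryl ketone and the primary alcohol together only on protonation. The closest known reaction type is the single addition of an organolithium reagent to a γ-butyrolactone at low temperature to give a γ-hydroxy ketone. No ring is closed: the step opens the lactone ring of the 3,7-dioxabicyclo[3.3.0]octan-2-one and leaves the oxolane ring intact. No new stereocentre is made; the three centres of 9 are carried over, and the cis relation of the aroyl and hydroxymethyl groups follows directly from the cis ring fusion of 9. The step needs mono-addition without enolisation: the carbonyl stays masked in 12 until the cold quench and only 1.05 equiv of 11 is used, the ring-fusion alpha hydrogen is hindered, and the epimerisable ketone appears only after buffered protonation.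

**Compound list**

1 | 3,4-dimethoxybenzaldehyde | COc1ccc(C=O)cc1OC | starting material
2 | methyl 4-oxobutanoate | COC(=O)CCC=O | starting material
3 | methyl (3S,4R)-4-(3,4-dimethoxyphenyl)-3-formyl-4-hydroxybutanoate (anti aldol) | COc1ccc([C@H](O)[C@@H](C=O)CC(=O)OC)cc1OC | intermediate
4 | methyl (3R,4R)-4-(3,4-dimethoxyphenyl)-4-hydroxy-3-(hydroxymethyl)butanoate | COc1ccc([C@H](O)[C@@H](CO)CC(=O)OC)cc1OC | intermediate
5 | (4R)-4-[(R)-(3,4-dimethoxyphenyl)(hydroxy)methyl]oxolan-2-one | COc1ccc([C@H](O)[C@@H]2CC(=O)OC2)cc1OC | intermediate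
6 | (S)-(3,4-dimethoxyphenyl)[(3R)-5-oxooxolan-3-yl]methyl formate | COc1ccc([C@@H](OC=O)[C@@H]2CC(=O)OC2)cc1OC | intermediate
7 | (3aR,4S,6aR)-4-(3,4-dimethoxyphenyl)-6-hydroxytetrahydro-1H,3H-furo[3,4-c]furan-1-one (cis-fused lactol, both configurations at C6, in equilibrium with its open hydroxymethylidene form) | COc1ccc([C@H]2OC(O)[C@@H]3C(=O)OC[C@H]23)cc1OC | intermediate
8 | (3aR,4S)-4-(3,4-dimethoxyphenyl)-3a,4-dihydro-1H,3H-furo[3,4-c]furan-1-one (enol ether C6=C6a, aryl trans to the lactone CH2) | COc1ccc([C@H]2OC=C3C(=O)OC[C@H]23)cc1OC | intermediate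
9 | (3aR,4S,6aR)-4-(3,4-dimethoxyphenyl)tetrahydro-1H,3H-furo[3,4-c]furan-1-one, the same as (1R,5R,6S)-6-(3,4-dimethoxyphenyl)-3,7-dioxabicyclo[3.3.0]octan-2-one (cis-fused, aryl exo) | COc1ccc([C@H]2OC[C@@H]3C(=O)OC[C@H]23)cc1OC | intermediate
10 | 5-bromo-1,2,3-trimethoxybenzene | COc1cc(Br)cc(OC)c1OC | starting material
11 | 3,4,5-trimethoxyphenyllithium | [Li]c1cc(OC)c(OC)c(OC)c1 | intermediate
12 | lithium (3aR,4S,6aR)-4-(3,4-dimethoxyphenyl)-1-(3,4,5-trimethoxyphenyl)tetrahydro-1H,3H-furo[3,4-c]furan-1-olate (either configuration at C1) | COc1ccc([C@H]2OC[C@@H]3C([O-])(c4cc(OC)c(OC)c(OC)c4)OC[C@H]23)cc1OC.[Li+] | intermediate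
13 | [(3R,4R,5S)-5-(3,4-dimethoxyphenyl)-4-(hydroxymethyl)oxolan-3-yl](3,4,5-trimethoxyphenyl)methanone | COc1ccc([C@H]2OC[C@H](C(=O)c3cc(OC)c(OC)c(OC)c3)[C@@H]2CO)cc1OC | target

**Count**

Total steps: 5. Longest linear sequence: 5 steps (from 1 and 2 to 13).

**Steps most likely to fail**

Step 3. The amide base may attack the formyl group and cleave the formate, or the enolate may displace the benzylic formate in a three-membered ring closure, before the 5-exo acyl transfer takes place; the loss of water may also stall. The fallback sets out from 5 and comes back at 8, replacing steps 2 and 3 by C-formylation followed by an inverting ether closure. The dianion of 5 (LiN(SiMe3)2, 2.2 equiv, THF, −78 °C) is treated with excess 2,2,2-trifluoroethyl formate, which should formylate both the alpha carbon and the carbinol oxygen to give (R)-(3,4-dimethoxyphenyl)[(3R)-4-(hydroxymethylidene)-5-oxooxolan-3-yl]methyl formate F1. KHCO3 in MeOH cleaves the carbinol formate to give (4R)-4-[(R)-(3,4-dimethoxyphenyl)(hydroxy)methyl]-3-(hydroxymethylidene)oxolan-2-one F2. Intramolecular Mitsunobu etherification (PPh3, DIAD, THF, 0 °C), in which the acidic enol oxygen displaces the activated benzylic alcohol in a 5-exo-tet closure with inversion, should then give 8.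

Step 2. The electron-rich benzylic alkoxyphosphonium ion may ionise, with loss of stereochemical fidelity at the carbinol carbon, or eliminate. The fallback sets out from 5 and comes back at 6, and sets the carbinol centre by reagent-controlled reduction instead of SN2 inversion. Dess–Martin periodinane (CH2Cl2, NaHCO3) oxidises 5 to (4R)-4-(3,4-dimethoxybenzoyl)oxolan-2-one F3. Reduction with BH3·SMe2 under (R)-2-methyl-CBS-oxazaborolidine catalysis (THF, −20 °C) should give (4R)-4-[(S)-(3,4-dimethoxyphenyl)(hydroxy)methyl]oxolan-2-one F4. O-formylation with acetic formic anhydride and pyridine (0 °C) gives 6 with retention.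

Step 5. The hemiketalate may collapse early and take up a second aryllithium, the aryllithium may deprotonate the lactone instead of adding, or the centre alpha to the new ketone may epimerise during work-up. The fallback sets out from 9 and comes back at 13, and goes through a Weinreb amide instead of direct lactone opening. Me(MeO)NH·HCl and Me2AlCl (CH2Cl2, 0 °C) open the lactone to (3R,4R,5S)-5-(3,4-dimethoxyphenyl)-4-(hydroxymethyl)-N-methoxy-N-methyloxolane-3-carboxamide F5. This is silylated at once (Et3SiCl, imidazole, DMF) to stop relactonisation, giving (3R,4R,5S)-5-(3,4-dimethoxyphenyl)-N-methoxy-N-methyl-4-{[(triethylsilyl)oxy]methyl}oxolane-3-carboxamide F6. Aryllithium 11 (THF, −78 °C) then adds once, through the stable N-methoxy chelate, to give [(3R,4R,5S)-5-(3,4-dimethoxyphenyl)-4-{[(triethylsilyl)oxy]methyl}oxolan-3-yl](3,4,5-trimethoxyphenyl)methanone F7. HF·pyridine (THF, 0 °C) removes the silyl ether to give 13.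

**Further compounds**

F1 | step 3 | (R)-(3,4-dimethoxyphenyl)[(3R)-4-(hydroxymethylidene)-5-oxooxolan-3-yl]methyl formate | COc1ccc([C@H](OC=O)[C@H]2COC(=O)C2=CO)cc1OC
F2 | step 3 | (4R)-4-[(R)-(3,4-dimethoxyphenyl)(hydroxy)methyl]-3-(hydroxymethylidene)oxolan-2-one | COc1ccc([C@H](O)[C@H]2COC(=O)C2=CO)cc1OC
F3 | step 2 | (4R)-4-(3,4-dimethoxybenzoyl)oxolan-2-one | COc1ccc(C(=O)[C@@H]2CC(=O)OC2)cc1OC
F4 | step 2 | (4R)-4-[(S)-(3,4-dimethoxyphenyl)(hydroxy)methyl]oxolan-2-one | COc1ccc([C@@H](O)[C@@H]2CC(=O)OC2)cc1OC
F5 | step 5 | (3R,4R,5S)-5-(3,4-dimethoxyphenyl)-4-(hydroxymethyl)-N-methoxy-N-methyloxolane-3-carboxamide | COc1ccc([C@H]2OC[C@H](C(=O)N(C)OC)[C@@H]2CO)cc1OC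
F6 | step 5 | (3R,4R,5S)-5-(3,4-dimethoxyphenyl)-N-methoxy-N-methyl-4-{[(triethylsilyl)oxy]methyl}oxolane-3-carboxamide | COc1ccc([C@H]2OC[C@H](C(=O)N(C)OC)[C@@H]2CO[Si](CC)(CC)CC)cc1OC
F7 | step 5 | [(3R,4R,5S)-5-(3,4-dimethoxyphenyl)-4-{[(triethylsilyl)oxy]methyl}oxolan-3-yl](3,4,5-trimethoxyphenyl)methanone | COc1ccc([C@H]2OC[C@H](C(=O)c3cc(OC)c(OC)c(OC)c3)[C@@H]2CO[Si](CC)(CC)CC)cc1OC
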